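Ring labels: ring A carries the sulfate. Ring B is the central ring (C1–O–ring A, C2–O–ring C, Br on C3, C4 and C5, H on C6). Ring C is the 4-bromo-2-iodophenyl ring.
Retrosynthesis: cut the S–O bond of the sulfate, trace the ring A hydroxyl back to a formyl group, and cut the C4–Br and C5–Br bonds of ring B. Then cut the ring A carbon–oxygen ether bond and last the C2–O bond of ring B, each ether going back to an ortho-fluorobenzaldehyde and a phenol.
Enabling feature: C4 and C5 of ring B lie para to the ether oxygens on C1 and C2, and ring B alone has two oxygen donors with both para positions open. On rings A and C every position para to oxygen is filled, and these rings carry CHO/Br/Br and Br/I. The C3 bromine comes with the building block.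
Forward: no ring is built. Three purchased benzene rings are joined in the order C + B, then A, by two fluoride displacements with a Baeyer–Villiger oxidation between them. Ring B is then dibrominated, the ring A aldehyde becomes the phenol, and the phenol is sulfated.
Stereochemistry: the target has no stereocentre and no double-bond geometry, so nothing has to be set.

Key step: step 4

Assumption: the target is made as drawn, as the hydrogen sulfate (free acid); the pyridinium salt formed first is converted by proton exchange.

Step 1
Reactants: 1 3-bromo-2-fluorobenzaldehyde; 2 4-bromo-2-iodophenol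
Product: 3 3-bromo-2-(4-bromo-2-iodophenoxy)benzaldehyde
Conditions: K2CO3, DMF, 90 °C
Reagents that add atoms: none
Why: Nucleophilic aromatic substitution by addition–elimination, in which the ortho formyl group stabilises the Meisenheimer adduct at the C–F carbon, fluoride is by far the best leaving group present, and the carbon–bromine and carbon–iodine bonds, none of them ortho or para to the formyl group, stay untouched in the absence of copper.

Step 2
Reactants: 3 3-bromo-2-(4-bromo-2-iodophenoxy)benzaldehyde
Product: 5 3-bromo-2-(4-bromo-2-iodophenoxy)phenol, via aryl formate 4 (not isolated)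
Conditions: mCPBA, KH2PO4, CH2Cl2, rt, dark; aq Na2S2O3/NaHCO3 wash; then MeOH–THF, cat. HCl, rt
Reagents that add atoms: mCPBA (3-chloroperoxybenzoic acid), O=C(OO)c1cccc(Cl)c1
Why: Baeyer–Villiger oxidation of an ortho-aryloxybenzaldehyde, in which the Criegee adduct expels 3-chlorobenzoate as the oxygen-substituted aryl group migrates, methanol then transesterifies the labile formate, and the buffered medium free of strong acid plus the thiosulfate wash keep the aryl iodide monovalent.

Step 3
Reactants: 5 3-bromo-2-(4-bromo-2-iodophenoxy)phenol; 6 3,5-dibromo-2-fluorobenzaldehyde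
Product: 7 3,5-dibromo-2-[3-bromo-2-(4-bromo-2-iodophenoxy)phenoxy]benzaldehyde
Conditions: Cs2CO3, DMF, 80 °C
Reagents that add atoms: none
Why: A second nucleophilic aromatic substitution, in which the loosely paired caesium phenoxide of 5 adds at the fluorine-bearing carbon activated by the ortho formyl group and by both bromines inductively, while ring C is too weakly activated for a Smiles migration to the neighbouring phenoxide.

Step 4
Reactants: 7 3,5-dibromo-2-[3-bromo-2-(4-bromo-2-iodophenoxy)phenoxy]benzaldehyde
Product: 9 3,5-dibromo-2-[3,4,5-tribromo-2-(4-bromo-2-iodophenoxy)phenoxy]benzaldehyde, via ring B monobromide 8 (not isolated)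
Conditions: NBS (1.05 equiv), TFA–CH2Cl2, cat. H2SO4, 0 °C→rt, dark; then NBS (1.05 equiv), more H2SO4, rt
Reagents that add atoms: N-bromosuccinimide (NBS), O=C1CCC(=O)N1Br
Why: Acid-activated NBS transfers a bromine cation to ring B in two successive electrophilic aromatic substitutions, each through a Wheland intermediate whose charge is taken up by a para ether oxygen: first at C4, para to the oxygen on C1 (its lone pair conjugates with ring B because the doubly ortho-substituted ring A stands perpendicular), giving 8, then at C5, para to the oxygen on C2 and ortho to the new bromine, giving 9. The closest known reactions are the 4,5-dibromination of veratrole and other catechol diethers, the 2,3-dihalogenation of dibenzo-p-dioxin, and the NBS/acid bromination of deactivated benzaldehydes, which leaves the formyl group intact. No ring closes and no stereocentre forms. The step needs ring selectivity, site selectivity and a stop after two bromines: ring A has a formyl group, two bromines and no free position ortho or para to its oxygen, ring C has only one free position ortho to its oxygen, which is meta to both halogens and pressed against ring B, and C6 of ring B has no para oxygen and lies under the face of ring A. The weakest point, ipso attack at the carbon–iodine bond, is countered by the bromide-free medium, which offers no good nucleophile to carry the iodine away as a cation, so attack there should revert, while darkness and exclusion of water protect the aldehyde hydrogen. Adding NBS in two portions and raising the acid strength only for the slower second substitution keeps the electrophile no stronger than each stage needs, and the tribrominated ring B of 9 is too electron-poor to react further.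

Step 5
Reactants: 9 3,5-dibromo-2-[3,4,5-tribromo-2-(4-bromo-2-iodophenoxy)phenoxy]benzaldehyde
Product: 11 3,5-dibromo-2-[3,4,5-tribromo-2-(4-bromo-2-iodophenoxy)phenoxy]phenol, via aryl formate 10 (not isolated)
Conditions: mCPBA, KH2PO4, CH2Cl2, 40 °C, dark; aq Na2S2O3/NaHCO3 wash; then MeOH–THF, cat. HCl, rt
Reagents that add atoms: mCPBA (3-chloroperoxybenzoic acid), O=C(OO)c1cccc(Cl)c1
Why: Baeyer–Villiger oxidation as in step 2, where the ortho ether oxygen and the relief of crowding at the formyl carbon favour migration of ring A over hydride (a pattern known from brominated 2-aryloxybenzaldehydes on the way to hydroxylated polybromodiphenyl ethers), and acid-catalysed methanolysis frees the phenol without forming a phenoxide that could start a Smiles migration of ring B.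

Step 6
Reactants: 11 3,5-dibromo-2-[3,4,5-tribromo-2-(4-bromo-2-iodophenoxy)phenoxy]phenol
Product: 13 bromoiesol B sulfate (3,5-dibromo-2-[3,4,5-tribromo-2-(4-bromo-2-iodophenoxy)phenoxy]phenyl hydrogen sulfate), via pyridinium sulfate salt 12 (not isolated)
Conditions: SO3·pyridine, pyridine, rt→40 °C; EtOAc extraction; strongly acidic cation-exchange resin (H+ form), MeOH, 0 °C
Reagents that add atoms: sulfur trioxide–pyridine complex, O=S(=O)([O-])[n+]1ccccc1
Why: O-Sulfation of a phenol with the SO3–pyridine complex, in which the only nucleophilic site, the phenol oxygen, attacks sulfur as pyridine leaves, and cold proton exchange on the resin gives the hydrogen sulfate before acid-catalysed loss of SO3 can set in.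

Compound list
1 | 3-bromo-2-fluorobenzaldehyde | O=Cc1cccc(Br)c1F | starting material
2 | 4-bromo-2-iodophenol | Oc1ccc(Br)cc1I | starting material
3 | 3-bromo-2-(4-bromo-2-iodophenoxy)benzaldehyde | O=Cc1cccc(Br)c1Oc1ccc(Br)cc1I | intermediate
4 | 3-bromo-2-(4-bromo-2-iodophenoxy)phenyl formate | O=COc1cccc(Br)c1Oc1ccc(Br)cc1I | intermediate
5 | 3-bromo-2-(4-bromo-2-iodophenoxy)phenol | Oc1cccc(Br)c1Oc1ccc(Br)cc1I | intermediate
6 | 3,5-dibromo-2-fluorobenzaldehyde | O=Cc1cc(Br)cc(Br)c1F | starting material
7 | 3,5-dibromo-2-[3-bromo-2-(4-bromo-2-iodophenoxy)phenoxy]benzaldehyde | O=Cc1cc(Br)cc(Br)c1Oc1cccc(Br)c1Oc1ccc(Br)cc1I | intermediate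
8 | 3,5-dibromo-2-[3,4-dibromo-2-(4-bromo-2-iodophenoxy)phenoxy]benzaldehyde | O=Cc1cc(Br)cc(Br)c1Oc1ccc(Br)c(Br)c1Oc1ccc(Br)cc1I | intermediate
9 | 3,5-dibromo-2-[3,4,5-tribromo-2-(4-bromo-2-iodophenoxy)phenoxy]benzaldehyde | O=Cc1cc(Br)cc(Br)c1Oc1cc(Br)c(Br)c(Br)c1Oc1ccc(Br)cc1I | intermediate
10 | 3,5-dibromo-2-[3,4,5-tribromo-2-(4-bromo-2-iodophenoxy)phenoxy]phenyl formate | O=COc1cc(Br)cc(Br)c1Oc1cc(Br)c(Br)c(Br)c1Oc1ccc(Br)cc1I | intermediate
11 | 3,5-dibromo-2-[3,4,5-tribromo-2-(4-bromo-2-iodophenoxy)phenoxy]phenol | Oc1cc(Br)cc(Br)c1Oc1cc(Br)c(Br)c(Br)c1Oc1ccc(Br)cc1I | intermediate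
12 | pyridinium 3,5-dibromo-2-[3,4,5-tribromo-2-(4-bromo-2-iodophenoxy)phenoxy]phenyl sulfate | [O-]S(=O)(=O)Oc1cc(Br)cc(Br)c1Oc1cc(Br)c(Br)c(Br)c1Oc1ccc(Br)cc1I.c1cc[nH+]cc1 | intermediate
13 | bromoiesol B sulfate | O=S(=O)(O)Oc1cc(Br)cc(Br)c1Oc1cc(Br)c(Br)c(Br)c1Oc1ccc(Br)cc1I | target

Total step count: 6. Longest linear sequence: 6 steps (from 1 or 2 to 13).

Steps most likely to fail

Step 4. Once ring B carries two bromines it has lost most of its electronic lead. The second substitution may then be overtaken by ipso substitution at the carbon–iodine bond, by attack on ring C, or by attack at C6 of ring B.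
- The fallback buys the C5 bromine with the building block and lets a free hydroxyl place the C4 bromine. It sets out from 2 and 6 and returns at 9.
- Fluoride displacement on 6 by 2 (K2CO3, DMF, 90 °C) should give 3,5-dibromo-2-(4-bromo-2-iodophenoxy)benzaldehyde F1.
- Buffered mCPBA leads through 3,5-dibromo-2-(4-bromo-2-iodophenoxy)phenyl formate F2, and methanolysis gives 3,5-dibromo-2-(4-bromo-2-iodophenoxy)phenol F3.
- One equivalent of Bu4NBr3, a para-selective reagent for phenols, in CH2Cl2–MeOH at 0 °C brominates para to the hydroxyl. These conditions are far too mild for ring C or the carbon–iodine bond, and the product is 3,4,5-tribromo-2-(4-bromo-2-iodophenoxy)phenol F4.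
- A second displacement on 6 (Cs2CO3, DMF, 80 °C) delivers 9.

Step 5. On the electron-poor ring A, hydride migration in the Criegee adduct may outrun aryl migration, and prolonged exposure to peracid may oxidise the iodine.
- The fallback replaces the oxygen insertion by a nitrogen detour. It sets out from 9 and returns at 11.
- Pinnick oxidation (NaClO2, NaH2PO4, 2-methyl-2-butene, t-BuOH–THF–water) should give 3,5-dibromo-2-[3,4,5-tribromo-2-(4-bromo-2-iodophenoxy)phenoxy]benzoic acid F5.
- Diphenylphosphoryl azide and Et3N in toluene convert it into the corresponding benzoyl azide F6. At 90 °C this undergoes Curtius rearrangement to the aryl isocyanate F7.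
- Aqueous HCl in dioxane hydrolyses the isocyanate to 3,5-dibromo-2-[3,4,5-tribromo-2-(4-bromo-2-iodophenoxy)phenoxy]aniline F8.
- Diazotisation with NaNO2 in H2SO4–AcOH gives the arenediazonium hydrogen sulfate F9, whose solution is run into boiling dilute H2SO4 to give 11.
- Ring closure onto C6 of ring B, the only free neighbouring position, should be slow because that ring carries three bromines.

Step 3. A hindered phenoxide may add only slowly to a fluoride flanked on both sides. Base-induced degradation of the aldehyde partner on long heating (disproportionation, capture by amine from the solvent) could then overtake ether formation.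
- The fallback changes the activating group and adds a reduction. It sets out from 5 and returns at 7.
- Phenol 5 is coupled with purchased 3,5-dibromo-2-fluorobenzonitrile (N#Cc1cc(Br)cc(Br)c1F; Cs2CO3, DMSO, 80–100 °C). Its linear, base-stable cyano group leaves more room at the reacting carbon. The product is 3,5-dibromo-2-[3-bromo-2-(4-bromo-2-iodophenoxy)phenoxy]benzonitrile F10.
- One equivalent of i-Bu2AlH in toluene at −78 °C adds once to the nitrile without touching the aryl halides. The aldimine F11, released from aluminium on acidic work-up, hydrolyses to 7.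

Further compounds
F1 | step 4 | 3,5-dibromo-2-(4-bromo-2-iodophenoxy)benzaldehyde | O=Cc1cc(Br)cc(Br)c1Oc1ccc(Br)cc1I
F2 | step 4 | 3,5-dibromo-2-(4-bromo-2-iodophenoxy)phenyl formate | O=COc1cc(Br)cc(Br)c1Oc1ccc(Br)cc1I
F3 | step 4 | 3,5-dibromo-2-(4-bromo-2-iodophenoxy)phenol | Oc1cc(Br)cc(Br)c1Oc1ccc(Br)cc1I
F4 | step 4 | 3,4,5-tribromo-2-(4-bromo-2-iodophenoxy)phenol | Oc1cc(Br)c(Br)c(Br)c1Oc1ccc(Br)cc1I
F5 | step 5 | 3,5-dibromo-2-[3,4,5-tribromo-2-(4-bromo-2-iodophenoxy)phenoxy]benzoic acid | O=C(O)c1cc(Br)cc(Br)c1Oc1cc(Br)c(Br)c(Br)c1Oc1ccc(Br)cc1I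
F6 | step 5 | 3,5-dibromo-2-[3,4,5-tribromo-2-(4-bromo-2-iodophenoxy)phenoxy]benzoyl azide | [N-]=[N+]=NC(=O)c1cc(Br)cc(Br)c1Oc1cc(Br)c(Br)c(Br)c1Oc1ccc(Br)cc1I
F7 | step 5 | 3,5-dibromo-2-[3,4,5-tribromo-2-(4-bromo-2-iodophenoxy)phenoxy]phenyl isocyanate | O=C=Nc1cc(Br)cc(Br)c1Oc1cc(Br)c(Br)c(Br)c1Oc1ccc(Br)cc1I
F8 | step 5 | 3,5-dibromo-2-[3,4,5-tribromo-2-(4-bromo-2-iodophenoxy)phenoxy]aniline | Nc1cc(Br)cc(Br)c1Oc1cc(Br)c(Br)c(Br)c1Oc1ccc(Br)cc1I
F9 | step 5 | 3,5-dibromo-2-[3,4,5-tribromo-2-(4-bromo-2-iodophenoxy)phenoxy]benzenediazonium hydrogen sulfate | N#[N+]c1cc(Br)cc(Br)c1Oc1cc(Br)c(Br)c(Br)c1Oc1ccc(Br)cc1I.OS(=O)(=O)[O-]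
F10 | step 3 | 3,5-dibromo-2-[3-bromo-2-(4-bromo-2-iodophenoxy)phenoxy]benzonitrile | N#Cc1cc(Br)cc(Br)c1Oc1cccc(Br)c1Oc1ccc(Br)cc1I
F11 | step 3 | 3,5-dibromo-2-[3-bromo-2-(4-bromo-2-iodophenoxy)phenoxy]benzaldimine | N=Cc1cc(Br)cc(Br)c1Oc1cccc(Br)c1Oc1ccc(Br)cc1I
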